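The target is a bicyclo[3.2.1]octene: a six-membered ring (C1 allyl bridgehead, C2=C3 enol ether, C4, C5 methoxy bridgehead, C8 ketone) spanned by C6 (aryl) and C7 (methyl). Oxygen on C4, C5 and C8 in a row is the signature of an alpha-ketol shift. Moving C6 back from C5 to C4 reveals a bicyclo[2.2.2]octenone, which divides across C1–C7 and C4–C6 into (E)-isoelemicin and a 5-allyl-3-methoxy-2-silyloxy ortho-quinone monoketal. One enantioselective [4+2] cycloaddition closes the ring C1, C2, C3, C4, C6, C7, forms both bonds and sets four stereocentres; fluoride then triggers the shift.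

Key step: step 8

Remarks
- The core labels are used throughout: C1 allyl bridgehead, C2=C3 enol ether, C4 oxygenated carbon, C5, C6 aryl carbon, C7 methyl carbon, C8 ketal or ketone carbon. In the bicyclo[3.2.1] compounds they are also the locants of the names. The bicyclo[2.2.2] compounds carry systematic names, with the core labels added in brackets. Ar = 3,4,5-trimethoxyphenyl; TBS = tert-butyldimethylsilyl.
- The sense of induction of the Cu(OTf)2 bis(oxazoline) catalyst cannot be predicted. The ligand is defined as the antipode that gives the required enantiomer of the adduct.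
- The (E)-propenyl unit comes from a geometry-retaining cross-coupling, because a non-stabilised ethylidene ylide would give mainly the (Z)-alkene and hence the wrong C7 epimer.
- The phenol oxygen that becomes the C5 carbonyl is unveiled last, from a formyl group and almost without base. The two neighbouring ring oxygens are therefore distinguished by construction and the silyl group has little chance to migrate.
- The ketal is hydrolysed before C4 is reduced. Afterwards the C3 enol ether would no longer be protected by conjugation, and the ketal methoxy group syn to C4 would block the required hydride face.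

Step 1
Reactants: 1 2,5-dimethoxyphenol
Product: 2 2-hydroxy-3,6-dimethoxybenzaldehyde
Conditions: MgCl2, Et3N, (CH2O)n, MeCN, reflux; aq. HCl
Reagents that add atoms: paraformaldehyde (as formaldehyde), C=O
Why: Casiraghi–Skattebøl ortho-formylation, in which the magnesium phenoxide delivers formaldehyde only to an ortho position and C6 is the single free ortho carbon, so no regiochemical choice arises.

Step 2
Reactants: 2 2-hydroxy-3,6-dimethoxybenzaldehyde; 3 allyl bromide
Product: 4 2-(allyloxy)-3,6-dimethoxybenzaldehyde
Conditions: K2CO3, DMF, 60 °C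
Reagents that add atoms: none
Why: Williamson ether synthesis on the only hydroxyl group, which is alkylated cleanly by carbonate in a dipolar aprotic solvent.

Step 3
Reactants: 4 2-(allyloxy)-3,6-dimethoxybenzaldehyde
Product: 7 5-allyl-2-hydroxy-3,6-dimethoxybenzaldehyde, via ortho-dienone 5 (not isolated), via para-dienone 6 (not isolated)
Conditions: N,N-diethylaniline, 190 °C, degassed
Reagents that add atoms: none
Why: Para-Claisen rearrangement: both ortho carbons are substituted, so the [3,3] shift to an ortho carbon is followed by a Cope [3,3] shift that relays the allyl group to the free para carbon, and tautomerisation then restores the phenol with the allyl group beside the C6 methoxy group.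

Step 4
Reactants: 7 5-allyl-2-hydroxy-3,6-dimethoxybenzaldehyde
Product: 8 5-allyl-2-(tert-butyldimethylsilyloxy)-3,6-dimethoxybenzaldehyde
Conditions: TBSCl, imidazole, DMF, rt
Reagents that add atoms: tert-butyldimethylsilyl chloride, C[Si](C)(Cl)C(C)(C)C
Why: Imidazole-promoted O-silylation of the single phenol, which fixes the silyl group on the oxygen that becomes the C4 substituent of the diene.

Step 5
Reactants: 8 5-allyl-2-(tert-butyldimethylsilyloxy)-3,6-dimethoxybenzaldehyde
Product: 10 3-allyl-6-(tert-butyldimethylsilyloxy)-2,5-dimethoxyphenol, via aryl formate 9 (not isolated)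
Conditions: mCPBA, CH2Cl2, 0 °C; then MeOH, KHCO3 (0.1 equiv), 0 °C
Reagents that add atoms: 3-chloroperbenzoic acid (mCPBA), OOC(=O)c1cccc(Cl)c1
Why: Baeyer–Villiger (Dakin-type) oxidation in which the electron-rich 2,6-dioxygenated aryl group should migrate well before the terminal alkene is epoxidised at 0 °C, followed by near-neutral methanolysis of the labile aryl formate, so that the phenol appears beside the silyl ether without a long-lived phenoxide.

Step 6
Reactants: 10 3-allyl-6-(tert-butyldimethylsilyloxy)-2,5-dimethoxyphenol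
Product: 11 5-allyl-2-(tert-butyldimethylsilyloxy)-3,6,6-trimethoxycyclohexa-2,4-dien-1-one
Conditions: PhI(OAc)2, MeOH, 0 °C; quick filtration through neutral alumina, used at once
Reagents that add atoms: methanol, CO
Why: Oxidative dearomatisation of a 2-methoxyphenol by a hypervalent iodine reagent, in which methanol adds to the methoxy-bearing ortho carbon (better donor-stabilised and less shielded than the silyloxy carbon) to give the ortho-quinone monoketal, whose three ring substituents should retard self-dimerisation.

Step 7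
Reactants: 12 5-bromo-1,2,3-trimethoxybenzene; 13 (E)-prop-1-enylboronic acid pinacol ester
Product: 14 (E)-isoelemicin
Conditions: Pd(dppf)Cl2 (3 mol%), K2CO3, 1,4-dioxane/H2O, 80 °C
Reagents that add atoms: none
Why: Suzuki–Miyaura cross-coupling, in which transmetalation and reductive elimination retain the alkene geometry, so the (E)-propenyl group is transferred intact.

Step 8
Reactants: 11 5-allyl-2-(tert-butyldimethylsilyloxy)-3,6,6-trimethoxycyclohexa-2,4-dien-1-one; 14 (E)-isoelemicin
Product: 15 (1S,4S,7R,8S)-4-allyl-1-(tert-butyldimethylsilyloxy)-3,3,6-trimethoxy-8-methyl-7-(3,4,5-trimethoxyphenyl)bicyclo[2.2.2]oct-5-en-2-one (core labels: allyl on C1, silyloxy on C4, ketone C5, aryl on C6 syn to C2=C3, methyl on C7 syn to the C8 ketal)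
Conditions: Cu(OTf)2 (10 mol%), 2,2'-isopropylidenebis(4-tert-butyl-2-oxazoline) (11 mol%, the enantiomer that delivers 15), 4 Å molecular sieves, CH2Cl2, −40 → 0 °C, dienone added slowly to the alkene
Reagents that add atoms: none
Why: Proposed new method: a chiral-Lewis-acid-catalysed inverse-electron-demand Diels–Alder reaction of a masked ortho-benzoquinone, argued as follows: dienone 11 is an electron-poor diene whose C5 carbonyl oxygen and one C8 methoxy oxygen can chelate divalent copper, which lowers its LUMO and holds the bis(oxazoline) ligand over one face, so that the nucleophilic methyl-bearing alkene carbon C7 bonds first to the delta carbon C1 and the benzylic carbon C6 then closes onto the alpha carbon C4 in one concerted but asynchronous [4+2] event. The closest known reaction types are the uncatalysed cycloadditions of masked ortho-benzoquinones with propenylarenes and the Cu(OTf)2 bis(oxazoline)-catalysed inverse-demand hetero-Diels–Alder reactions of chelating unsaturated alpha-keto esters with electron-rich alkenes. The single ring formed, the six-membered carbocycle C1–C2–C3–C4–C6–C7, is closed by intermolecular suprafacial [4+2] addition across the diene termini C1 and C4, which turns the cyclohexadienone into the bicyclo[2.2.2]octenone. The bridgeheads C1 and C4 are tied to each other by the ring and take their absolute sense from the diene face that the ligand leaves open, C6 is set by endo approach (aryl under C2=C3 and away from the C8 ketal) and C7 by the (E) geometry of 14, which places methyl trans to aryl. Regio-, endo- and facial selectivity are all required: the first is secured by the polarity match of diene and styrene, the second by secondary overlap of the aryl ring with the dienone together with the bulk of the ketal, and the third by the twofold-symmetric ligand, which must tell apart the two enantiotopic ketal methoxy groups when the Cu(OTf)2 complex binds.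

Step 9
Reactants: 15 the Diels–Alder adduct
Product: 17 (1S,5S,6R,7S)-1-allyl-5-hydroxy-3,8,8-trimethoxy-7-methyl-6-(3,4,5-trimethoxyphenyl)bicyclo[3.2.1]oct-2-en-4-one, via bridgehead ketol 16 (not isolated)
Conditions: TBAF, THF, 0 °C → rt; aq. NH4Cl
Reagents that add atoms: none
Why: Fluoride-induced desilylation followed by an alpha-ketol (acyloin) rearrangement, in which the C4 alkoxide pushes C6 suprafacially and with retention onto the C5 carbonyl carbon, the equilibrium being drawn to the bicyclo[3.2.1] isomer by conjugation of the new C4 ketone with C2=C3, while the new C5 stereocentre is dictated by the rigid bicyclic frame.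

Step 10
Reactants: 17 the bicyclo[3.2.1] alpha-ketol
Product: 18 (1S,5S,6R,7S)-1-allyl-3,5,8,8-tetramethoxy-7-methyl-6-(3,4,5-trimethoxyphenyl)bicyclo[3.2.1]oct-2-en-4-one
Conditions: NaH, MeI, DMF, 0 °C → rt
Reagents that add atoms: iodomethane, CI
Why: Williamson O-methylation of the tertiary alkoxide, the only nucleophilic site because neither the C4 ketone nor the C8 ketal carbon has an enolisable neighbour.

Step 11
Reactants: 18 the C5 methyl ether
Product: 19 (1S,5R,6R,7S)-1-allyl-3,5-dimethoxy-7-methyl-6-(3,4,5-trimethoxyphenyl)bicyclo[3.2.1]oct-2-ene-4,8-dione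
Conditions: TFA/H2O (9:1), CH2Cl2, 0 °C → rt
Reagents that add atoms: water, O
Why: Acid-catalysed ketal hydrolysis carried out at the enone stage, where the C3 methoxy group belongs to an alpha-methoxy enone and therefore resists protonation at C2, while the allyl group, the aryl ethers and the tertiary methyl ether tolerate aqueous acid.

Step 12
Reactants: 19 the 4,8-dione
Product: 20 (1S,4R,5S,6R,7S)-1-allyl-4-hydroxy-3,5-dimethoxy-7-methyl-6-(3,4,5-trimethoxyphenyl)bicyclo[3.2.1]oct-2-en-8-one (hydroxyl on the C6–C7 side)
Conditions: NaBH4 (1 equiv), CeCl3·7H2O, MeOH/CH2Cl2, −78 °C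
Reagents that add atoms: none
Why: Luche 1,2-reduction, in which the cerium-activated conjugated C4 carbonyl, held between the C3 and C5 methoxy oxygens, is expected to react before the C8 ketone that lies between two quaternary carbons and beside the C7 methyl group, and hydride enters C4 from the face syn to the small C8 carbonyl because the endo aryl group on C6 blocks the other face, which sets (4R).

Step 13
Reactants: 20 the C4 alcohol
Product: 21 (1S,4R,5S,6R,7S)-1-allyl-3,5-dimethoxy-7-methyl-8-oxo-6-(3,4,5-trimethoxyphenyl)bicyclo[3.2.1]oct-2-en-4-yl acetate (CNP0181407.1)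
Conditions: Ac2O, pyridine, DMAP (cat.), CH2Cl2, 0 °C → rt
Reagents that add atoms: acetic anhydride, CC(=O)OC(C)=O
Why: DMAP-catalysed acylation of the only hydroxyl group, which touches no stereocentre and gives the target.

Compound list
1 | 2,5-dimethoxyphenol | COc1ccc(OC)c(O)c1 | starting material
2 | 2-hydroxy-3,6-dimethoxybenzaldehyde | COc1ccc(OC)c(C=O)c1O | intermediate
3 | allyl bromide | C=CCBr | starting material
4 | 2-(allyloxy)-3,6-dimethoxybenzaldehyde | COc1ccc(OC)c(C=O)c1OCC=C | intermediate
5 | ortho-dienone, 5-allyl-2,5-dimethoxy-6-oxocyclohexa-1,3-diene-1-carbaldehyde (racemic, transient, not isolated) | O=CC1=C(OC)C=CC(OC)(CC=C)C1=O | intermediate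
6 | para-dienone, 3-allyl-2,5-dimethoxy-6-oxocyclohexa-1,4-diene-1-carbaldehyde (racemic, transient, not isolated) | O=CC1=C(OC)C(CC=C)C=C(OC)C1=O | intermediate
7 | 5-allyl-2-hydroxy-3,6-dimethoxybenzaldehyde | O=Cc1c(O)c(OC)cc(CC=C)c1OC | intermediate
8 | 5-allyl-2-(tert-butyldimethylsilyloxy)-3,6-dimethoxybenzaldehyde | O=Cc1c(O[Si](C)(C)C(C)(C)C)c(OC)cc(CC=C)c1OC | intermediate
9 | aryl formate, 3-allyl-6-(tert-butyldimethylsilyloxy)-2,5-dimethoxyphenyl formate (not isolated) | O=COc1c(O[Si](C)(C)C(C)(C)C)c(OC)cc(CC=C)c1OC | intermediate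
10 | 3-allyl-6-(tert-butyldimethylsilyloxy)-2,5-dimethoxyphenol | Oc1c(O[Si](C)(C)C(C)(C)C)c(OC)cc(CC=C)c1OC | intermediate
11 | 5-allyl-2-(tert-butyldimethylsilyloxy)-3,6,6-trimethoxycyclohexa-2,4-dien-1-one (key-step precursor; core labels: C5 carbonyl, C4 silyloxy, C3 methoxy, C2 H, C1 allyl, C8 ketal) | O=C1C(O[Si](C)(C)C(C)(C)C)=C(OC)C=C(CC=C)C1(OC)OC | intermediate
12 | 5-bromo-1,2,3-trimethoxybenzene | COc1cc(Br)cc(OC)c1OC | starting material
13 | (E)-prop-1-enylboronic acid pinacol ester, (E)-4,4,5,5-tetramethyl-2-(prop-1-en-1-yl)-1,3,2-dioxaborolane | C/C=C/B1OC(C)(C)C(C)(C)O1 | starting material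
14 | (E)-isoelemicin, (E)-1,2,3-trimethoxy-5-(prop-1-en-1-yl)benzene | C/C=C/c1cc(OC)c(OC)c(OC)c1 | intermediate
15 | (1S,4S,7R,8S)-4-allyl-1-(tert-butyldimethylsilyloxy)-3,3,6-trimethoxy-8-methyl-7-(3,4,5-trimethoxyphenyl)bicyclo[2.2.2]oct-5-en-2-one (key-step product; aryl syn to the enol ether bridge, methyl syn to the ketal carbon) | C=CC[C@]12C=C(OC)[C@](O[Si](C)(C)C(C)(C)C)(C(=O)C1(OC)OC)[C@@H](c1cc(OC)c(OC)c(OC)c1)[C@@H]2C | intermediate
16 | bridgehead ketol, (1S,4S,7R,8S)-4-allyl-1-hydroxy-3,3,6-trimethoxy-8-methyl-7-(3,4,5-trimethoxyphenyl)bicyclo[2.2.2]oct-5-en-2-one (present as its alkoxide, not isolated) | C=CC[C@]12C=C(OC)[C@](O)(C(=O)C1(OC)OC)[C@@H](c1cc(OC)c(OC)c(OC)c1)[C@@H]2C | intermediate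
17 | (1S,5S,6R,7S)-1-allyl-5-hydroxy-3,8,8-trimethoxy-7-methyl-6-(3,4,5-trimethoxyphenyl)bicyclo[3.2.1]oct-2-en-4-one (aryl endo; methyl exo) | C=CC[C@]12C=C(OC)C(=O)[C@](O)(C1(OC)OC)[C@@H](c1cc(OC)c(OC)c(OC)c1)[C@@H]2C | intermediate
18 | (1S,5S,6R,7S)-1-allyl-3,5,8,8-tetramethoxy-7-methyl-6-(3,4,5-trimethoxyphenyl)bicyclo[3.2.1]oct-2-en-4-one | C=CC[C@]12C=C(OC)C(=O)[C@](OC)(C1(OC)OC)[C@@H](c1cc(OC)c(OC)c(OC)c1)[C@@H]2C | intermediate
19 | (1S,5R,6R,7S)-1-allyl-3,5-dimethoxy-7-methyl-6-(3,4,5-trimethoxyphenyl)bicyclo[3.2.1]oct-2-ene-4,8-dione | C=CC[C@]12C=C(OC)C(=O)[C@](OC)(C1=O)[C@@H](c1cc(OC)c(OC)c(OC)c1)[C@@H]2C | intermediate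
20 | (1S,4R,5S,6R,7S)-1-allyl-4-hydroxy-3,5-dimethoxy-7-methyl-6-(3,4,5-trimethoxyphenyl)bicyclo[3.2.1]oct-2-en-8-one | C=CC[C@]12C=C(OC)[C@@H](O)[C@](OC)(C1=O)[C@@H](c1cc(OC)c(OC)c(OC)c1)[C@@H]2C | intermediate
21 | (1S,4R,5S,6R,7S)-1-allyl-3,5-dimethoxy-7-methyl-8-oxo-6-(3,4,5-trimethoxyphenyl)bicyclo[3.2.1]oct-2-en-4-yl acetate | C=CC[C@]12C=C(OC)[C@@H](OC(C)=O)[C@](OC)(C1=O)[C@@H](c1cc(OC)c(OC)c(OC)c1)[C@@H]2C | target

Total step count: 13. Longest linear sequence: 12 (steps 1–6 and 8–13); step 7 is a one-step branch.

Steps most likely to fail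

1. Step 8 (proposed new method). What may go wrong: weak facial discrimination by the catalyst, or ionisation of the dimethyl ketal by the Lewis acid, which would divert the dienone into cationic addition or rearomatisation. The fallback uses known chemistry and sets out from 11 and 14. The uncatalysed cycloaddition in toluene at 110 °C (sealed tube, alkene in excess) should give the same endo adduct as a racemate, that is 15 together with its mirror image, the enantiomeric adduct F1. The two are separated by preparative chromatography on an amylose tris(3,5-dimethylphenylcarbamate) stationary phase, and the route is rejoined at 15.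

2. Step 12. What may go wrong: loss of chemoselectivity, with hydride attacking the strained C8 bridge ketone as fast as or faster than the conjugated C4 carbonyl. The fallback sets out from 19 and turns that preference to use. NaBH4 alone (MeOH/CH2Cl2, −78 °C) should reduce the C8 ketone first, hydride arriving over the enone bridge, to give the 8-hydroxy enone F2; the C8 configuration is of no consequence. TESOTf and 2,6-lutidine give the 8-triethylsilyl ether F3. Luche reduction, now with a single carbonyl group and the same facial bias, gives the allylic alcohol F4, and Ac2O/pyridine/DMAP gives the silyl ether acetate F5. TBAF buffered with AcOH frees the 8-hydroxy acetate F6, and Dess–Martin periodinane with NaHCO3 restores the C8 ketone, so the sequence comes back to the route at 21.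

3. Step 10. What may go wrong: under strongly basic conditions the congested tertiary alkoxide may revert through the ketol shift or fragment, and its alkylation may be sluggish. The fallback sets out from 17 and methylates the neutral alcohol with trimethyloxonium tetrafluoroborate and 1,8-bis(dimethylamino)naphthalene in CH2Cl2. No alkoxide is formed, so the skeleton cannot revert, and the route is rejoined at 18; this fallback makes no new compound (F0).

Further compounds
F1 | step 8 | (1R,4R,7S,8R)-4-allyl-1-(tert-butyldimethylsilyloxy)-3,3,6-trimethoxy-8-methyl-7-(3,4,5-trimethoxyphenyl)bicyclo[2.2.2]oct-5-en-2-one (enantiomer of 15) | C=CC[C@@]12C=C(OC)[C@@](O[Si](C)(C)C(C)(C)C)(C(=O)C1(OC)OC)[C@H](c1cc(OC)c(OC)c(OC)c1)[C@H]2C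
F2 | step 12 | (1S,5R,6R,7S,8S)-1-allyl-8-hydroxy-3,5-dimethoxy-7-methyl-6-(3,4,5-trimethoxyphenyl)bicyclo[3.2.1]oct-2-en-4-one (hydroxyl on the C6–C7 side) | C=CC[C@]12C=C(OC)C(=O)[C@](OC)([C@H]1O)[C@@H](c1cc(OC)c(OC)c(OC)c1)[C@@H]2C
F3 | step 12 | (1S,5R,6R,7S,8S)-1-allyl-3,5-dimethoxy-7-methyl-8-(triethylsilyloxy)-6-(3,4,5-trimethoxyphenyl)bicyclo[3.2.1]oct-2-en-4-one | C=CC[C@]12C=C(OC)C(=O)[C@](OC)([C@H]1O[Si](CC)(CC)CC)[C@@H](c1cc(OC)c(OC)c(OC)c1)[C@@H]2C
F4 | step 12 | (1S,4R,5S,6R,7S,8S)-1-allyl-3,5-dimethoxy-7-methyl-8-(triethylsilyloxy)-6-(3,4,5-trimethoxyphenyl)bicyclo[3.2.1]oct-2-en-4-ol | C=CC[C@]12C=C(OC)[C@@H](O)[C@](OC)([C@H]1O[Si](CC)(CC)CC)[C@@H](c1cc(OC)c(OC)c(OC)c1)[C@@H]2C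
F5 | step 12 | (1S,4R,5S,6R,7S,8S)-1-allyl-3,5-dimethoxy-7-methyl-8-(triethylsilyloxy)-6-(3,4,5-trimethoxyphenyl)bicyclo[3.2.1]oct-2-en-4-yl acetate | C=CC[C@]12C=C(OC)[C@@H](OC(C)=O)[C@](OC)([C@H]1O[Si](CC)(CC)CC)[C@@H](c1cc(OC)c(OC)c(OC)c1)[C@@H]2C
F6 | step 12 | (1S,4R,5R,6R,7S,8S)-1-allyl-8-hydroxy-3,5-dimethoxy-7-methyl-6-(3,4,5-trimethoxyphenyl)bicyclo[3.2.1]oct-2-en-4-yl acetate | C=CC[C@]12C=C(OC)[C@@H](OC(C)=O)[C@](OC)([C@H]1O)[C@@H](c1cc(OC)c(OC)c(OC)c1)[C@@H]2C
F0 | step 10 | none | none
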